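**Plan** (eudesmane numbering: ring A = C1–C5/C10, ring B = C5–C10, C11–C13 = acrylate, C15 = methyl on C4; α = face opposite the C10 methyl)
- Retrosynthesis first removes the C6 angelate, the C11=C13 methylene and the C12 ester level, then takes the C4 carbinol back to a C4 ketone and the C5–H/C8–OH pair back to a C5–O–C8 ether bridge.
- C5–C10 and C8–C9 are then cut together, giving a 2,4-disubstituted furan tied through C4–C1 to an isopropenyl ketone.
- The enabling feature: C5–C6–C7–C8 of ring B is a masked furan (C5, C8 = α-carbons, the furan oxygen becomes the C8 hydroxyl, C7 = β-carbon with the side chain), and C9=C10 with its methyl and the C1 carbonyl is an isopropenyl ketone four atoms (C1–C4) from C5.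
- Forward: furan building block, chiral furyl carbinol, enone; one intramolecular furan Diels–Alder reaction closes rings A and B; C4 oxidation and SmI2 cut the bridge to the trans-decalin; then C4, C1, C6/C7, angelate, acrylate.
- Stereochemistry: the (R)-C4 carbinol (asymmetric transfer hydrogenation) sets the absolute sense of the cycloaddition; the tether geometry puts the C10 methyl anti to the oxygen bridge (8α-O, 10β-Me).
- C5, C1, C4, C6 and C7 are then set by α-face attack, away from the axial C10 and C4 methyl groups.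

Key step: step 8

Step 1
Reactants: 1 3-bromofuran; 2 oxirane
Product: 4 2-(furan-3-yl)ethan-1-ol, via furan-3-yllithium 3 (not isolated)
Conditions: n-BuLi, THF, −78 °C; then oxirane, BF3·OEt2, −78 °C; aq. NH4Cl
Reagents that add atoms: none
Why: Halogen–lithium exchange gives furan-3-yllithium, which should open the BF3-activated epoxide at −78 °C before it can isomerise to the 2-lithio isomer (organolithium epoxide opening); no stereocenter is formed.

Step 2
Reactants: 4 2-(furan-3-yl)ethan-1-ol
Product: 5 3-{2-[(4-methoxybenzyl)oxy]ethyl}furan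
Conditions: NaH, 4-methoxybenzyl chloride, Bu4NI (cat.), THF/DMF, 0 °C → rt
Reagents that add atoms: 4-methoxybenzyl chloride, COc1ccc(CCl)cc1
Why: Williamson etherification; the PMB ether should survive the Lewis acid, SmI2, hydride and borane steps and is removed oxidatively later in the presence of the angelate.

Step 3
Reactants: 5 3-{2-[(4-methoxybenzyl)oxy]ethyl}furan
Product: 6 2-(4-{2-[(4-methoxybenzyl)oxy]ethyl}furan-2-yl)-4,4,5,5-tetramethyl-1,3,2-dioxaborolane
Conditions: [Ir(OMe)(cod)]2 (cat.), 4,4'-di-tert-butyl-2,2'-bipyridine (cat.), B2pin2, THF, rt → 50 °C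
Reagents that add atoms: bis(pinacolato)diboron, CC1(C)OB(OC1(C)C)B1OC(C)(C)C(C)(C)O1
Why: Iridium-catalysed C–H borylation is sterically controlled and should functionalise the furan α-position remote from the 3-substituent, fixing the 2,4-pattern that electrophilic acylation would not give.

Step 4
Reactants: 6 furan-2-yl pinacol boronate; 7 methyl 4-chloro-4-oxobutanoate
Product: 8 methyl 4-(4-{2-[(4-methoxybenzyl)oxy]ethyl}furan-2-yl)-4-oxobutanoate
Conditions: Pd(PPh3)4 (cat.), Cs2CO3, toluene (anhydrous), 90 °C
Reagents that add atoms: none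
Why: Acylative Suzuki–Miyaura coupling (oxidative addition of the acid chloride, transmetalation of the 2-furylboronate, reductive elimination) installs C4–C1 as a γ-keto ester; the anhydrous base limits protodeboronation.

Step 5
Reactants: 8 γ-keto ester
Product: 10 (5R)-5-(4-{2-[(4-methoxybenzyl)oxy]ethyl}furan-2-yl)dihydrofuran-2(3H)-one, via (4R)-hydroxy ester 9 (not isolated)
Conditions: RuCl(p-cymene)[(R,R)-TsDPEN] (cat.), HCO2H/Et3N (5:2), rt; then TsOH (cat.), toluene, rt
Reagents that add atoms: none
Why: Noyori asymmetric transfer hydrogenation of the 2-furyl ketone, in which the (R,R) catalyst should give the (R)-carbinol (furyl acting as the aryl group), followed by acid-catalysed lactonisation of the γ-hydroxy ester.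

Step 6
Reactants: 10 (5R)-lactone; 11 isopropenylmagnesium bromide
Product: 13 (6R)-6-hydroxy-6-(4-{2-[(4-methoxybenzyl)oxy]ethyl}furan-2-yl)-2-methylhex-1-en-3-one, via Weinreb amide 12 (not isolated)
Conditions: MeNH(OMe)·HCl, i-PrMgCl, THF, −20 °C; then isopropenylmagnesium bromide, −20 → 0 °C; aq. NH4Cl
Reagents that add atoms: none
Why: The chloromagnesium amide opens the lactone to the Weinreb amide as its magnesium alkoxide, and the chelated tetrahedral intermediate stops the Grignard addition at the isopropenyl ketone (Weinreb ketone synthesis); the carbinol center is untouched.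

Step 7
Reactants: 13 (6R)-hydroxy enone
Product: 14 (6R)-6-[(tert-butyldimethylsilyl)oxy]-6-(4-{2-[(4-methoxybenzyl)oxy]ethyl}furan-2-yl)-2-methylhex-1-en-3-one
Conditions: TBSCl, imidazole, DMF, 0 °C → rt
Reagents that add atoms: tert-butyldimethylsilyl chloride, CC(C)(C)[Si](C)(C)Cl
Why: Standard silylation; the TBS ether shields the furfuryl oxygen from the Lewis acid of step 8 and is the bulky group that will sit equatorial in the forming ring A.

Step 8
Reactants: 14 TBS-protected furyl enone
Product: 15 oxa-bridged cycloadduct (C5–O–C8 ether bridge on the α-face, 4α-OTBS, 10β-methyl, C1 ketone, C6=C7 alkene carrying the 2-(PMB-oxy)ethyl chain on C7)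
Conditions: MeAlCl2 (2 equiv), CH2Cl2, −78 °C; aq. potassium sodium tartrate, −78 °C → rt
Reagents that add atoms: none
Why: MeAlCl2 binds the C1 carbonyl and the furan (C5–C8 as diene) adds to the isopropenyl C9=C10 in a concerted, asynchronous, normal-demand [4π+2π] cycloaddition that forms C5–C10 and C8–C9 together. The closest known reaction type is the Lewis-acid-promoted intramolecular Diels–Alder reaction of furans with tethered enones, including α-methyl enones that deliver an angular methyl group. Ring B closes as the cyclohexene of a 7-oxabicyclo[2.2.1]heptene (six-membered, suprafacial on both partners, oxygen bridging C5 and C8), and ring A closes as a six-membered carbocycle through the four-atom tether C1–C4, fused at C5–C10 with the tether exo (syn to the oxygen bridge). C5 and C8 are set together by suprafacial addition to the furan; C10 is set by the tether, which can span only the exo position without distorting ring A, so the methyl is endo and anti to the bridge (future 8α-O/10β-Me); the absolute sense comes from C4, whose OTBS group sits equatorial in the chair-like forming ring A to avoid the 1,3-diaxial clash with the C10 methyl. The step needs π-facial selectivity with respect to C4 and exo tether geometry; both rest on the short tether and the equatorial preference, and since the cycloaddition is reversible under the Lewis acid the same, thermodynamically preferred adduct should accumulate at −78 °C.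

Step 9
Reactants: 15 oxa-bridged cycloadduct
Product: 16 oxa-bridged 4α-alcohol
Conditions: Bu4NF, AcOH, THF, 0 °C
Reagents that add atoms: none
Why: Fluoride-mediated desilylation, buffered with acetic acid to keep the adduct away from base, frees the C4 carbinol without touching a stereocenter.

Step 10
Reactants: 16 oxa-bridged 4α-alcohol
Product: 17 oxa-bridged 1,4-dione
Conditions: Dess–Martin periodinane, CH2Cl2, 0 °C
Reagents that add atoms: none
Why: Dess–Martin oxidation under neutral, cold conditions converts the C4 carbinol, whose stereochemical task is done, into the α-alkoxy ketone needed to cut the bridge.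

Step 11
Reactants: 17 oxa-bridged 1,4-dione
Product: 18 trans-fused 8α-hydroxy-6-ene-1,4-dione (5α-H, 10β-methyl)
Conditions: SmI2 (2.5 equiv), THF/MeOH, −78 °C
Reagents that add atoms: none
Why: SmI2 reduction of an α-alkoxy ketone: the C4 ketyl expels the axial, stereoelectronically aligned C5–O bond, a second electron gives the samarium dienolate, and kinetic α-protonation by methanol at C5 from the α-face (axial, anti to the C10 methyl) should give the trans ring fusion while the oxygen stays on C8 as the 8α-hydroxyl.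

Step 12
Reactants: 18 8α-hydroxy-6-ene-1,4-dione
Product: 19 8α-hydroxy-4-methylene-6-en-1-one
Conditions: Zn, CH2Br2, TiCl4, THF/CH2Cl2, 0 °C → rt
Reagents that add atoms: dibromomethane, BrCBr
Why: Takai–Lombardo methylenation is non-basic, so the β,γ-unsaturated ketone should neither epimerise at C5 nor conjugate, and it should select the C4 ketone over the C1 ketone, which is shielded by the adjacent quaternary C10.

Step 13
Reactants: 19 8α-hydroxy-4-methylene-6-en-1-one
Product: 21 1β,4α,8α-triol (4β-methyl, C6=C7 alkene), via C15 organomercurial 20 (not isolated)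
Conditions: Hg(OAc)2, THF/H2O, rt; then NaOH, NaBH4, 0 °C → rt
Reagents that add atoms: water, O
Why: Markovnikov oxymercuration–demercuration should react at the 1,1-disubstituted C4=C15 alkene much faster than at the trisubstituted ring alkene, with water attacking C4 along the equatorial (α) trajectory because the axial one is blocked by the C10 methyl (4α-OH, 4β-CH3), and the same NaBH4 reduces the C1 ketone by axial attack anti to the C10 methyl (1β-OH).

Step 14
Reactants: 21 1β,4α,8α-triol
Product: 22 1β,8α-bis-TBS ether with free 4α-hydroxyl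
Conditions: TBSCl, imidazole, DMAP (cat.), DMF, 40 °C
Reagents that add atoms: tert-butyldimethylsilyl chloride, CC(C)(C)[Si](C)(C)Cl
Why: Silylation of the two secondary hydroxyls (C1, C8) should leave the hindered tertiary C4 hydroxyl free.

Step 15
Reactants: 22 bis-TBS ether
Product: 24 4α,6α-diol (7α-H, side chain β), via cyclic alkylborane 23 (not isolated)
Conditions: BH3·THF, THF, 0 °C → rt; then NaOH, H2O2, 0 °C
Reagents that add atoms: hydrogen peroxide, OO
Why: Hydroboration–oxidation: syn addition of B–H to C6=C7 from the α-face (the β-face is screened by the axial C10 and C4 methyl groups), boron at the less substituted C6, then oxidation with retention, should set 6α-OH and 7α-H.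

Step 16
Reactants: 24 4α,6α-diol; 25 angelic acid
Product: 27 6α-angelate (PMB ether, bis-TBS ether), via mixed anhydride 26 (not isolated)
Conditions: 2,4,6-trichlorobenzoyl chloride, Et3N, toluene, rt; then 24, toluene, 80 °C
Reagents that add atoms: none
Why: Yamaguchi-type esterification through the 2,4,6-trichlorobenzoyl mixed anhydride, run without DMAP so that the (Z)-alkene should not isomerise to the tiglate, acylates the secondary C6 hydroxyl while the tertiary C4 hydroxyl stays free.

Step 17
Reactants: 27 6α-angelate PMB ether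
Product: 28 C12 primary alcohol
Conditions: DDQ, CH2Cl2/pH 7 buffer, 0 °C
Reagents that add atoms: none
Why: Oxidative PMB cleavage by DDQ (benzylic hydride abstraction, hydrolysis of the oxocarbenium ion) is compatible with the angelate and the silyl ethers.

Step 18
Reactants: 28 C12 primary alcohol
Product: 29 C12 aldehyde
Conditions: Dess–Martin periodinane, CH2Cl2, 0 °C → rt
Reagents that add atoms: none
Why: Dess–Martin oxidation of the primary alcohol to the aldehyde; the tertiary hydroxyl is inert.

Step 19
Reactants: 29 C12 aldehyde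
Product: 30 α-methylene aldehyde (C11=C13)
Conditions: aq. formaldehyde, pyrrolidine (cat.), propionic acid (cat.), i-PrOH, 45 °C
Reagents that add atoms: formaldehyde, C=O
Why: Amine-catalysed Mannich condensation with formaldehyde followed by elimination (organocatalytic α-methylenation of aldehydes) builds C11=C13 without strong base, so the angelate is spared and C7, which is not enolisable, keeps its configuration.

Step 20
Reactants: 30 α-methylene aldehyde
Product: 31 α-methylene carboxylic acid
Conditions: NaClO2, NaH2PO4, 2-methyl-2-butene, t-BuOH/H2O, 0 °C → rt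
Reagents that add atoms: sodium chlorite, [Na+].[O-]Cl=O
Why: Pinnick oxidation converts the enal into the acrylic acid without touching the alkenes, the hypochlorite by-product being trapped by 2-methyl-2-butene.

Step 21
Reactants: 31 α-methylene carboxylic acid
Product: 32 methyl ester, bis-TBS ether
Conditions: Me3SiCHN2, toluene/MeOH, 0 °C
Reagents that add atoms: trimethylsilyldiazomethane, C[Si](C)(C)C=[N+]=[N-]
Why: Esterification with trimethylsilyldiazomethane in methanol proceeds under neutral conditions that leave the angelate and the acrylate untouched.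

Step 22
Reactants: 32 methyl ester, bis-TBS ether
Product: 33 CNP0136844.1
Conditions: HF·pyridine, pyridine, THF, 0 °C → rt
Reagents that add atoms: none
Why: Buffered HF·pyridine cleaves both TBS ethers and should avoid acyl migration, conjugate addition to the acrylate and lactonisation of the freed C8 hydroxyl onto C12.

**Compound list**
1 | 3-bromofuran | Brc1ccoc1 | starting material
2 | oxirane | C1CO1 | starting material
3 | furan-3-yllithium | [Li]c1ccoc1 | intermediate
4 | 2-(furan-3-yl)ethan-1-ol | OCCc1ccoc1 | intermediate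
5 | 3-{2-[(4-methoxybenzyl)oxy]ethyl}furan | COc1ccc(COCCc2ccoc2)cc1 | intermediate
6 | 2-(4-{2-[(4-methoxybenzyl)oxy]ethyl}furan-2-yl)-4,4,5,5-tetramethyl-1,3,2-dioxaborolane | COc1ccc(COCCc2coc(B3OC(C)(C)C(C)(C)O3)c2)cc1 | intermediate
7 | methyl 4-chloro-4-oxobutanoate | COC(=O)CCC(=O)Cl | starting material
8 | methyl 4-(4-{2-[(4-methoxybenzyl)oxy]ethyl}furan-2-yl)-4-oxobutanoate | COC(=O)CCC(=O)c1cc(CCOCc2ccc(OC)cc2)co1 | intermediate
9 | methyl (4R)-4-hydroxy-4-(4-{2-[(4-methoxybenzyl)oxy]ethyl}furan-2-yl)butanoate | COC(=O)CC[C@@H](O)c1cc(CCOCc2ccc(OC)cc2)co1 | intermediate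
10 | (5R)-5-(4-{2-[(4-methoxybenzyl)oxy]ethyl}furan-2-yl)dihydrofuran-2(3H)-one | O=C1CC[C@H](c2cc(CCOCc3ccc(OC)cc3)co2)O1 | intermediate
11 | isopropenylmagnesium bromide | C=C(C)[Mg]Br | starting material
12 | (4R)-4-hydroxy-N-methoxy-4-(4-{2-[(4-methoxybenzyl)oxy]ethyl}furan-2-yl)-N-methylbutanamide | CON(C)C(=O)CC[C@@H](O)c1cc(CCOCc2ccc(OC)cc2)co1 | intermediate
13 | (6R)-6-hydroxy-6-(4-{2-[(4-methoxybenzyl)oxy]ethyl}furan-2-yl)-2-methylhex-1-en-3-one | C=C(C)C(=O)CC[C@@H](O)c1cc(CCOCc2ccc(OC)cc2)co1 | intermediate
14 | (6R)-6-[(tert-butyldimethylsilyl)oxy]-6-(4-{2-[(4-methoxybenzyl)oxy]ethyl}furan-2-yl)-2-methylhex-1-en-3-one | C=C(C)C(=O)CC[C@@H](O[Si](C)(C)C(C)(C)C)c1cc(CCOCc2ccc(OC)cc2)co1 | intermediate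
15 | oxa-bridged cycloadduct: C5–O–C8 bridge α, 4α-OTBS, 10β-methyl, C1 ketone, C6=C7 with 2-(PMB-oxy)ethyl on C7 | COc1ccc(COCCC2=C[C@]34O[C@H]2C[C@@]3(C)C(=O)CC[C@H]4O[Si](C)(C)C(C)(C)C)cc1 | intermediate
16 | oxa-bridged 4α-alcohol | COc1ccc(COCCC2=C[C@]34O[C@H]2C[C@@]3(C)C(=O)CC[C@H]4O)cc1 | intermediate
17 | oxa-bridged 1,4-dione | COc1ccc(COCCC2=C[C@]34O[C@H]2C[C@@]3(C)C(=O)CCC4=O)cc1 | intermediate
18 | trans-fused 8α-hydroxy-6-ene-1,4-dione (5α-H, 10β-methyl) | COc1ccc(COCCC2=C[C@@H]3[C@@](C)(C[C@@H]2O)C(=O)CCC3=O)cc1 | intermediate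
19 | 8α-hydroxy-4-methylene-6-en-1-one | COc1ccc(COCCC2=C[C@@H]3[C@@](C)(C[C@@H]2O)C(=O)CCC3=C)cc1 | intermediate
20 | C15 acetoxymercurio 4α,8α-diol 1-ketone | COc1ccc(COCCC2=C[C@@H]3[C@@](C)(C[C@@H]2O)C(=O)CC[C@@]3(C[Hg]OC(C)=O)O)cc1 | intermediate
21 | 1β,4α,8α-triol (4β-methyl, C6=C7) | COc1ccc(COCCC2=C[C@@H]3[C@@](C)(C[C@@H]2O)[C@H](O)CC[C@@]3(C)O)cc1 | intermediate
22 | 1β,8α-bis-TBS ether, 4α-ol | COc1ccc(COCCC2=C[C@@H]3[C@@](C)(C[C@@H]2O[Si](C)(C)C(C)(C)C)[C@H](O[Si](C)(C)C(C)(C)C)CC[C@@]3(C)O)cc1 | intermediate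
23 | cyclic alkylborane (boron on C6α, bound to the C4 oxygen) | COc1ccc(COCC[C@H]2[C@H]([BH]5)[C@@H]3[C@@](C)(C[C@@H]2O[Si](C)(C)C(C)(C)C)[C@H](O[Si](C)(C)C(C)(C)C)CC[C@@]3(C)O5)cc1 | intermediate
24 | 4α,6α-diol, 1β,8α-bis-TBS ether (7α-H) | COc1ccc(COCC[C@H]2[C@H](O)[C@@H]3[C@@](C)(C[C@@H]2O[Si](C)(C)C(C)(C)C)[C@H](O[Si](C)(C)C(C)(C)C)CC[C@@]3(C)O)cc1 | intermediate
25 | angelic acid, (Z)-2-methylbut-2-enoic acid | C/C=C(/C)C(=O)O | starting material
26 | angelic 2,4,6-trichlorobenzoic anhydride | C/C=C(/C)C(=O)OC(=O)c1c(Cl)cc(Cl)cc1Cl | intermediate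
27 | 6α-angelate, PMB ether, bis-TBS ether | COc1ccc(COCC[C@H]2[C@H](OC(=O)/C(C)=C\C)[C@@H]3[C@@](C)(C[C@@H]2O[Si](C)(C)C(C)(C)C)[C@H](O[Si](C)(C)C(C)(C)C)CC[C@@]3(C)O)cc1 | intermediate
28 | C12 primary alcohol | OCC[C@H]1[C@H](OC(=O)/C(C)=C\C)[C@@H]2[C@@](C)(C[C@@H]1O[Si](C)(C)C(C)(C)C)[C@H](O[Si](C)(C)C(C)(C)C)CC[C@@]2(C)O | intermediate
29 | C12 aldehyde | O=CC[C@H]1[C@H](OC(=O)/C(C)=C\C)[C@@H]2[C@@](C)(C[C@@H]1O[Si](C)(C)C(C)(C)C)[C@H](O[Si](C)(C)C(C)(C)C)CC[C@@]2(C)O | intermediate
30 | α-methylene aldehyde | C=C(C=O)[C@H]1[C@H](OC(=O)/C(C)=C\C)[C@@H]2[C@@](C)(C[C@@H]1O[Si](C)(C)C(C)(C)C)[C@H](O[Si](C)(C)C(C)(C)C)CC[C@@]2(C)O | intermediate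
31 | α-methylene carboxylic acid | C=C(C(=O)O)[C@H]1[C@H](OC(=O)/C(C)=C\C)[C@@H]2[C@@](C)(C[C@@H]1O[Si](C)(C)C(C)(C)C)[C@H](O[Si](C)(C)C(C)(C)C)CC[C@@]2(C)O | intermediate
32 | methyl ester, 1β,8α-bis-TBS ether | C=C(C(=O)OC)[C@H]1[C@H](OC(=O)/C(C)=C\C)[C@@H]2[C@@](C)(C[C@@H]1O[Si](C)(C)C(C)(C)C)[C@H](O[Si](C)(C)C(C)(C)C)CC[C@@]2(C)O | intermediate
33 | CNP0136844.1 | C=C(C(=O)OC)[C@H]1[C@H](OC(=O)/C(C)=C\C)[C@@H]2[C@@](C)(C[C@@H]1O)[C@H](O)CC[C@@]2(C)O | target

**Totals and risks**

Total step count: 22. Longest linear sequence: 22 steps (fully linear from 3-bromofuran).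

Step 8. The cycloaddition may stall or revert on work-up, and the Lewis acid may ionise the furfuryl silyl ether. The fallback activates the dienophile as a cation instead. Enone 14 would be converted with 1,2-bis(trimethylsilyloxy)ethane and catalytic TMSOTf (CH2Cl2, −78 °C) into the 2-isopropenyl-1,3-dioxolane F1. Catalytic TfOH at −78 °C should ionise F1 to the alkoxyallyl cation, which undergoes the intramolecular ionic Diels–Alder reaction with the furan and recloses to the adduct ketal F2. F2 cannot revert once the acid is quenched. Mild hydrolysis (PPTS, wet acetone) returns the route at 15.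

Step 13. Water may attack C4 with poor facial selectivity, or mercuration may compete at C6=C7. The fallback hydrates the C4=C15 alkene of 19 by the radical route (Mukaiyama hydration: Mn(dpm)3 cat., PhSiH3, O2, i-PrOH, 0 °C). Hydrogen-atom transfer gives the tertiary C4 radical, which is trapped by O2 from the open α-face, giving the 4α-hydroxy-1-ketone F3. NaBH4 in MeOH at 0 °C then reduces C1 and returns the route at 21.

Step 16. Acylation of the hindered, hydrogen-bonded C6 hydroxyl may be slow, and forcing conditions may isomerise the angeloyl group to the tigloyl group. The fallback builds the (Z)-alkene on the ester. Diol 24 would be esterified with the unhindered 2-[bis(2,2,2-trifluoroethoxy)phosphoryl]propanoic acid (diisopropylcarbodiimide, DMAP, CH2Cl2) to give the phosphonopropionate F4. Still–Gennari olefination of F4 with acetaldehyde (KN(SiMe3)2, 18-crown-6, THF, −78 °C) should give the (Z)-2-methylbut-2-enoate and return the route at 27.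

Further compounds
F1 | step 8 | 1,3-dioxolane of enone 14 | C=C(C)C1(CC[C@@H](O[Si](C)(C)C(C)(C)C)c2cc(CCOCc3ccc(OC)cc3)co2)OCCO1
F2 | step 8 | 1,3-dioxolane of cycloadduct 15 | COc1ccc(COCCC2=C[C@]34O[C@H]2C[C@@]3(C)C5(OCCO5)CC[C@H]4O[Si](C)(C)C(C)(C)C)cc1
F3 | step 13 | 4α,8α-dihydroxy-4β-methyl-6-en-1-one | COc1ccc(COCCC2=C[C@@H]3[C@@](C)(C[C@@H]2O)C(=O)CC[C@@]3(C)O)cc1
F4 | step 16 | 6α-{2-[bis(2,2,2-trifluoroethoxy)phosphoryl]propanoate} of 24 | COc1ccc(COCC[C@H]2[C@H](OC(=O)C(C)P(=O)(OCC(F)(F)F)OCC(F)(F)F)[C@@H]3[C@@](C)(C[C@@H]2O[Si](C)(C)C(C)(C)C)[C@H](O[Si](C)(C)C(C)(C)C)CC[C@@]3(C)O)cc1
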